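Cuts (eudesmane numbering): first the ester C–O bonds at O3 and O4 and the C3'–Cl bond, then C4–O and C4–C15, and last C5–C6 and C9–C10, which takes ring B apart.
Enabling feature: ring B is a cyclohexenone whose unit C6=C7–C8(=O)–C9 sits between the fusion atoms C5 and C10. O8 is para to C5, and the oxygenated C4 and C3 lie next to C5. This is the retron of a Diels–Alder reaction between a 2-siloxydiene and 2-methoxy-5-methyl-1,4-benzoquinone.
Forward: ring A enters flat as the quinone (O3 and O4 in place, C1=O as helper). Ring B closes in one cycloaddition with a diene that already carries C11 and is locked s-cis in a temporary O8–Si–O11 ring. The side chain is joined late as an epoxy acid.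
Helpers leave later: C1=O by Stork–Danheiser transposition and hydrogenation, and the silylene ring by dehydrogenation to the C6=C7 enone and then fluoride.
Stereochemistry: C10 comes from a chiral titanium diolate catalyst, C5 from equilibration to the trans-decalin, and C4 and C3 from α-face attack opposite the axial β-methyl groups. C2' and C3' come from Katsuki–Sharpless epoxidation and invertive chloride opening.

Key step: step 4

Numbering remark: ring A = C1–C5 and C10; ring B = C5–C10; C14 = methyl on C10; C15 = carbon on C4; C11 (with C12, C13) sits on C7. "Silylenedioxy" means the bridge O8–Si(t-Bu)2–O11, which closes a six-membered ring over C7=C8.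
Assumption: the complex from (R,R)-TADDOL is taken to leave open the quinone face that leads to the 10β-methyl series drawn. If the sense of induction is the opposite, (S,S)-TADDOL is used and nothing else changes. Compounds 1, 3 and 16 are taken as commercial.

Step 1
Reactants: 1 2-methoxy-5-methylphenol
Product: 2 2-methoxy-5-methyl-1,4-benzoquinone
Conditions: (KSO3)2NO, KH2PO4, H2O/acetone, 0 °C to rt
Reagents that add atoms: potassium nitrosodisulfonate (KSO3)2NO, [K+].[K+].[O]N(S(=O)(=O)[O-])S(=O)(=O)[O-]
Why: Teuber oxidation, in which one nitrosodisulfonate radical removes the phenolic hydrogen and a second one delivers oxygen to the free para position, should give the p-quinone, and no stereocentre is involved.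

Step 2
Reactants: 3 3,4-dimethylpent-3-en-2-one
Product: 5 4-hydroxy-4-methyl-3-methylidenepentan-2-one, via allylic hydroperoxide 4 (not isolated)
Conditions: O2, tetraphenylporphyrin (cat.), CH2Cl2, visible light, 0 °C; then PPh3, 0 °C
Reagents that add atoms: dioxygen, O=O
Why: Schenck ene reaction, in which singlet oxygen on α,β-unsaturated carbonyl compounds takes hydrogen from the alkyl group geminal to the carbonyl and places oxygen on the β-carbon, followed by phosphine reduction of the hydroperoxide; no stereocentre is formed.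

Step 3
Reactants: 5 4-hydroxy-4-methyl-3-methylidenepentan-2-one
Product: 6 2,2-di-tert-butyl-4,4-dimethyl-5,6-dimethylidene-1,3,2-dioxasilinane
Conditions: t-Bu2Si(OTf)2, Et3N, CH2Cl2, 0 °C to rt
Reagents that add atoms: di-tert-butylsilyl bis(trifluoromethanesulfonate), CC(C)(C)[Si](OS(=O)(=O)C(F)(F)F)(OS(=O)(=O)C(F)(F)F)C(C)(C)C
Why: O-silylation of the tertiary alcohol followed by intramolecular soft enolisation and O-silylation of the methyl ketone (only C9 carries α-hydrogens) should close a six-membered ring that protects O11, fixes the enol ether regiochemistry and holds the diene s-cis.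

Step 4
Reactants: 2 2-methoxy-5-methyl-1,4-benzoquinone; 6 2,2-di-tert-butyl-4,4-dimethyl-5,6-dimethylidene-1,3,2-dioxasilinane
Product: 8 trans-fused adduct (5αH,10β-methyl)-3-methoxy-8,11-(di-tert-butylsilylenedioxy)-15-noreudesma-2,7-diene-1,4-dione, via cis-fused adduct 7 (not isolated)
Conditions: TiCl2(Oi-Pr)2 (20 mol %), (R,R)-TADDOL (22 mol %), 4 Å MS, toluene, −78 to −30 °C; then DBU (0.5 equiv), rt
Reagents that add atoms: none
Why: Normal-electron-demand, concerted but asynchronous [4+2] cycloaddition in which the enol-ether terminus C9 of 6 leads the attack on C10 and C6–C5 closes in the same event; the closest known reaction type is the Diels–Alder reaction of 2-alkoxy-5-alkyl-1,4-benzoquinones with simple and 2-siloxy dienes under chelating chiral diolate complexes of tetravalent titanium. Ring B is the only ring closed and it closes by intermolecular suprafacial–suprafacial cycloaddition, so 7 is cis-fused, and endo or exo approach is without consequence because both diene termini are CH2. C10 is set by the catalyst, since the quinone is held as a five-membered chelate through O4 and the methoxy oxygen on C3 and an aryl group of the diolate covers one face of C5=C10. C5 is first set cis by the suprafacial addition and is then corrected by DBU through the C4 enolate to the more stable trans-fused 8, while quaternary C10 stays untouched and blocks aromatisation. Site selectivity needs C5=C10 to win over C2=C3, which the methoxy group secures by vinylogous-ester deactivation of C2=C3; regioselectivity needs C9 on C10, which follows because the same resonance weakens C1=O, the chelated C4=O makes its β-carbon C10 the most electrophilic atom, and the siloxy group makes C9 the most nucleophilic one. The silylene ring holds the otherwise twisted 2,3-disubstituted diene s-cis, which should supply the rate needed to build the quaternary centre at low temperature.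

Step 5
Reactants: 8 trans-fused adduct
Product: 9 (5αH)-3-methoxy-8,11-(di-tert-butylsilylenedioxy)eudesma-2,4(15),7-trien-1-one
Conditions: Cp2TiMe2, toluene, 65 °C, dark
Reagents that add atoms: dimethyltitanocene Cp2TiMe2, C[Ti](C)(C1C=CC=C1)C1C=CC=C1
Why: Petasis methylenation, whose thermally formed Cp2Ti=CH2 is non-basic and so leaves the acidic C5–H alone, should take the C4 ketone because C1 is a vinylogous-ester carbonyl flanked by quaternary C10.

Step 6
Reactants: 9 (5αH)-3-methoxy-8,11-(di-tert-butylsilylenedioxy)eudesma-2,4(15),7-trien-1-one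
Product: 11 (5αH)-8,11-(di-tert-butylsilylenedioxy)eudesma-1,4(15),7-trien-3-one, via allylic alcohol 10 (not isolated)
Conditions: i-Bu2AlH, CH2Cl2, −78 °C; then 10% aq oxalic acid, THF, 0 °C
Reagents that add atoms: water, O
Why: Stork–Danheiser transposition, in which 1,2-reduction of the vinylogous ester and acid-induced loss of the C1 hydroxyl with hydrolysis of the methyl enol ether move the carbonyl to C3 and remove the helper oxygen at C1, while the mild acid should spare the hindered silylene enol ether.

Step 7
Reactants: 11 (5αH)-8,11-(di-tert-butylsilylenedioxy)eudesma-1,4(15),7-trien-3-one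
Product: 13 (5αH)-4α-hydroxy-8,11-(di-tert-butylsilylenedioxy)eudesma-1,7-dien-3-one, via 4α-hydroperoxide 12 (not isolated)
Conditions: Mn(dpm)3 (10 mol %), PhSiH3, O2 (1 atm), i-PrOH/CH2Cl2, 0 °C; then P(OEt)3
Reagents that add atoms: dioxygen, O=O
Why: Mukaiyama-type reductive α-hydroxylation of an enone by hydrogen-atom transfer, in which the manganese hydride gives H to the open terminal C15, the tertiary α-keto radical at C4 takes up O2 on the α face opposite the axial 10β-methyl (4α-O, 4β-CH3), and the phosphite reduces the hydroperoxide, while the neopentyl C1=C2 enone and the tetrasubstituted enol ether should react more slowly.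

Step 8
Reactants: 13 (5αH)-4α-hydroxy-8,11-(di-tert-butylsilylenedioxy)eudesma-1,7-dien-3-one
Product: 15 (5αH)-8,11-(di-tert-butylsilylenedioxy)eudesm-7-ene-3β,4α-diol, via saturated ketol 14 (not isolated)
Conditions: H2 (1 atm), Pd/C, EtOH, rt; filter; NaBH4, 0 °C
Reagents that add atoms: none
Why: Heterogeneous hydrogenation should saturate only the disubstituted C1=C2 bond, and borohydride then attacks the C3 ketone axially from the α face, the β face being screened by the adjacent axial 4β-methyl, to give the equatorial 3β-alcohol.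

Step 9
Reactants: 16 (E)-2-methylbut-2-en-1-ol
Product: 17 [(2R,3R)-2,3-dimethyloxiran-2-yl]methanol
Conditions: Ti(Oi-Pr)4 (10 mol %), D-(−)-diethyl tartrate (12 mol %), t-BuOOH, 4 Å MS, CH2Cl2, −20 °C
Reagents that add atoms: tert-butyl hydroperoxide, CC(C)(C)OO
Why: Katsuki–Sharpless asymmetric epoxidation, in which the D-(−)-tartrate complex delivers oxygen to the face of the E-allylic alcohol that gives the (2R,3R)-epoxide and the alkene geometry fixes the trans relation of C1' and C4'.

Step 10
Reactants: 17 [(2R,3R)-2,3-dimethyloxiran-2-yl]methanol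
Product: 18 (2S,3R)-2,3-dimethyloxirane-2-carboxylic acid
Conditions: RuCl3·xH2O (2 mol %), NaIO4, MeCN/EtOAc/H2O, 0 °C to rt
Reagents that add atoms: water, O; sodium periodate NaIO4 as terminal oxidant, [Na+].[O-]I(=O)(=O)=O
Why: Catalytic RuO4 oxidation of a primary alcohol through the aldehyde hydrate to the acid leaves the epoxide and both stereocentres untouched, and the descriptor at C2' changes only by priority.

Step 11
Reactants: 15 (5αH)-8,11-(di-tert-butylsilylenedioxy)eudesm-7-ene-3β,4α-diol; 18 (2S,3R)-2,3-dimethyloxirane-2-carboxylic acid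
Product: 20 (5αH)-3β-[(2S,3R)-2,3-epoxy-2-methylbutanoyloxy]-8,11-(di-tert-butylsilylenedioxy)eudesm-7-en-4α-ol, via mixed anhydride 19 (not isolated)
Conditions: 18, 2,4,6-trichlorobenzoyl chloride, Et3N, toluene, rt; then 15, DMAP, rt to 40 °C
Reagents that add atoms: none
Why: Yamaguchi esterification, in which the compact epoxy acid is activated as its mixed anhydride and should acylate the secondary equatorial 3β-hydroxyl in preference to the tertiary 4α-hydroxyl without touching any stereocentre.

Step 12
Reactants: 20 (5αH)-3β-[(2S,3R)-2,3-epoxy-2-methylbutanoyloxy]-8,11-(di-tert-butylsilylenedioxy)eudesm-7-en-4α-ol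
Product: 21 (5αH)-4α-acetoxy-3β-[(2S,3R)-2,3-epoxy-2-methylbutanoyloxy]-8,11-(di-tert-butylsilylenedioxy)eudesm-7-ene
Conditions: Ac2O, DMAP, Et3N, CH2Cl2, 40 °C
Reagents that add atoms: acetic anhydride, CC(=O)OC(C)=O
Why: DMAP-catalysed acylation is strong enough for the equatorial tertiary 4α-alcohol, the only free hydroxyl left, and it is run before ring B becomes an enone so that no base meets a γ-acidic C5–H next to a leaving group on C4.

Step 13
Reactants: 21 (5αH)-4α-acetoxy-3β-[(2S,3R)-2,3-epoxy-2-methylbutanoyloxy]-8,11-(di-tert-butylsilylenedioxy)eudesm-7-ene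
Product: 22 (5αH)-4α-acetoxy-3β-[(2S,3R)-2,3-epoxy-2-methylbutanoyloxy]-11-[di-tert-butyl(hydroxy)silyloxy]eudesm-6-en-8-one
Conditions: DDQ, 2,6-lutidine, CH2Cl2, 0 °C to rt; aq NaHCO3 work-up
Reagents that add atoms: water, O
Why: DDQ dehydrogenation of a silyl enol ether, in which hydride leaves only from C6 because only that cation is stabilised by O8 (and C10 offers no hydrogen on the other side), followed by cleavage of the O8–Si bond, should give the C6=C7 enone with O11 still silylated, so retro-aldol loss of acetone is never possible.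

Step 14
Reactants: 22 (5αH)-4α-acetoxy-3β-[(2S,3R)-2,3-epoxy-2-methylbutanoyloxy]-11-[di-tert-butyl(hydroxy)silyloxy]eudesm-6-en-8-one
Product: 23 (5αH)-4α-acetoxy-3β-[(2R,3S)-3-chloro-2-hydroxy-2-methylbutanoyloxy]-11-[di-tert-butyl(hydroxy)silyloxy]eudesm-6-en-8-one
Conditions: HCl (1 M in Et2O), CH2Cl2, −20 to 0 °C
Reagents that add atoms: hydrogen chloride, Cl
Why: Acid-promoted SN2 opening of a glycidic ester, in which chloride attacks C3' because C2' is tertiary and adjacent to the carbonyl and can neither accept backside attack nor carry positive charge, so C3' is inverted to S and C2' keeps its oxygen (descriptor R by priority change).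

Step 15
Reactants: 23 (5αH)-4α-acetoxy-3β-[(2R,3S)-3-chloro-2-hydroxy-2-methylbutanoyloxy]-11-[di-tert-butyl(hydroxy)silyloxy]eudesm-6-en-8-one
Product: 24 CNP0119872.1
Conditions: HF·pyridine, pyridine, THF, 0 °C to rt
Reagents that add atoms: none
Why: Fluoride-driven cleavage of the silyl ether under acidic, non-basic conditions should free the 11-hydroxyl without closing the chlorohydrin back to the epoxide, eliminating the 4-acetate or epimerising C5.

Compound list
1 | 2-methoxy-5-methylphenol | COc1ccc(C)cc1O | starting material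
2 | 2-methoxy-5-methyl-1,4-benzoquinone | COC1=CC(=O)C(C)=CC1=O | intermediate
3 | 3,4-dimethylpent-3-en-2-one | CC(=O)C(C)=C(C)C | starting material
4 | 4-hydroperoxy-4-methyl-3-methylidenepentan-2-one | CC(=O)C(=C)C(C)(C)OO | intermediate
5 | 4-hydroxy-4-methyl-3-methylidenepentan-2-one | CC(=O)C(=C)C(C)(C)O | intermediate
6 | 2,2-di-tert-butyl-4,4-dimethyl-5,6-dimethylidene-1,3,2-dioxasilinane | C=C1O[Si](C(C)(C)C)(C(C)(C)C)OC(C)(C)C1=C | intermediate
7 | cis-fused adduct, (5βH,10β-methyl)-3-methoxy-8,11-(di-tert-butylsilylenedioxy)-15-noreudesma-2,7-diene-1,4-dione | O=C1C(OC)=CC(=O)[C@]2(C)CC3=C(C(C)(C)O[Si](C(C)(C)C)(C(C)(C)C)O3)C[C@@H]21 | intermediate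
8 | trans-fused adduct, (5αH,10β-methyl)-3-methoxy-8,11-(di-tert-butylsilylenedioxy)-15-noreudesma-2,7-diene-1,4-dione | O=C1C(OC)=CC(=O)[C@]2(C)CC3=C(C(C)(C)O[Si](C(C)(C)C)(C(C)(C)C)O3)C[C@H]21 | intermediate
9 | (5αH)-3-methoxy-8,11-(di-tert-butylsilylenedioxy)eudesma-2,4(15),7-trien-1-one | C=C1C(OC)=CC(=O)[C@]2(C)CC3=C(C(C)(C)O[Si](C(C)(C)C)(C(C)(C)C)O3)C[C@H]21 | intermediate
10 | (5αH)-3-methoxy-8,11-(di-tert-butylsilylenedioxy)eudesma-2,4(15),7-trien-1-ol (C1 configuration undefined, lost in the same step) | C=C1C(OC)=CC(O)[C@]2(C)CC3=C(C(C)(C)O[Si](C(C)(C)C)(C(C)(C)C)O3)C[C@H]21 | intermediate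
11 | (5αH)-8,11-(di-tert-butylsilylenedioxy)eudesma-1,4(15),7-trien-3-one | C=C1C(=O)C=C[C@]2(C)CC3=C(C(C)(C)O[Si](C(C)(C)C)(C(C)(C)C)O3)C[C@H]21 | intermediate
12 | (5αH)-4α-hydroperoxy-8,11-(di-tert-butylsilylenedioxy)eudesma-1,7-dien-3-one | OO[C@]1(C)C(=O)C=C[C@]2(C)CC3=C(C(C)(C)O[Si](C(C)(C)C)(C(C)(C)C)O3)C[C@H]21 | intermediate
13 | (5αH)-4α-hydroxy-8,11-(di-tert-butylsilylenedioxy)eudesma-1,7-dien-3-one | O[C@]1(C)C(=O)C=C[C@]2(C)CC3=C(C(C)(C)O[Si](C(C)(C)C)(C(C)(C)C)O3)C[C@H]21 | intermediate
14 | (5αH)-4α-hydroxy-8,11-(di-tert-butylsilylenedioxy)eudesm-7-en-3-one | O[C@]1(C)C(=O)CC[C@]2(C)CC3=C(C(C)(C)O[Si](C(C)(C)C)(C(C)(C)C)O3)C[C@H]21 | intermediate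
15 | (5αH)-8,11-(di-tert-butylsilylenedioxy)eudesm-7-ene-3β,4α-diol | O[C@]1(C)[C@@H](O)CC[C@]2(C)CC3=C(C(C)(C)O[Si](C(C)(C)C)(C(C)(C)C)O3)C[C@H]21 | intermediate
16 | (E)-2-methylbut-2-en-1-ol | C/C=C(\C)CO | starting material
17 | [(2R,3R)-2,3-dimethyloxiran-2-yl]methanol | OC[C@@]1(C)O[C@@H]1C | intermediate
18 | (2S,3R)-2,3-dimethyloxirane-2-carboxylic acid | OC(=O)[C@@]1(C)O[C@@H]1C | intermediate
19 | (2S,3R)-2,3-dimethyloxirane-2-carboxylic 2,4,6-trichlorobenzoic anhydride | O=C(OC(=O)[C@@]1(C)O[C@@H]1C)c1c(Cl)cc(Cl)cc1Cl | intermediate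
20 | (5αH)-3β-[(2S,3R)-2,3-epoxy-2-methylbutanoyloxy]-8,11-(di-tert-butylsilylenedioxy)eudesm-7-en-4α-ol | O[C@]1(C)[C@@H](OC(=O)[C@@]4(C)O[C@@H]4C)CC[C@]2(C)CC3=C(C(C)(C)O[Si](C(C)(C)C)(C(C)(C)C)O3)C[C@H]21 | intermediate
21 | (5αH)-4α-acetoxy-3β-[(2S,3R)-2,3-epoxy-2-methylbutanoyloxy]-8,11-(di-tert-butylsilylenedioxy)eudesm-7-ene | CC(=O)O[C@]1(C)[C@@H](OC(=O)[C@@]4(C)O[C@@H]4C)CC[C@]2(C)CC3=C(C(C)(C)O[Si](C(C)(C)C)(C(C)(C)C)O3)C[C@H]21 | intermediate
22 | (5αH)-4α-acetoxy-3β-[(2S,3R)-2,3-epoxy-2-methylbutanoyloxy]-11-[di-tert-butyl(hydroxy)silyloxy]eudesm-6-en-8-one | CC(=O)O[C@]1(C)[C@@H](OC(=O)[C@@]3(C)O[C@@H]3C)CC[C@]2(C)CC(=O)C(C(C)(C)O[Si](O)(C(C)(C)C)C(C)(C)C)=C[C@H]21 | intermediate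
23 | (5αH)-4α-acetoxy-3β-[(2R,3S)-3-chloro-2-hydroxy-2-methylbutanoyloxy]-11-[di-tert-butyl(hydroxy)silyloxy]eudesm-6-en-8-one | CC(=O)O[C@]1(C)[C@@H](OC(=O)[C@@](C)(O)[C@H](C)Cl)CC[C@]2(C)CC(=O)C(C(C)(C)O[Si](O)(C(C)(C)C)C(C)(C)C)=C[C@H]21 | intermediate
24 | CNP0119872.1, (3S,4S,5R,10R)-4-acetoxy-3-[(2R,3S)-3-chloro-2-hydroxy-2-methylbutanoyloxy]-11-hydroxyeudesm-6-en-8-one | CC(=O)O[C@]1(C)[C@@H](OC(=O)[C@@](C)(O)[C@H](C)Cl)CC[C@]2(C)CC(=O)C(C(C)(C)O)=C[C@H]21 | target

Total step count: 15. Longest linear sequence: 12 (steps 2–8 and 11–15).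

Steps most likely to fail

Step 4. The catalyst may discriminate poorly between the two quinone faces, the Lewis acid may cleave the silyl enol ether before cycloaddition, or the cis-to-trans equilibration may stay incomplete. The fallback gives up asymmetric catalysis for a racemic synthesis with resolution. It sets out from 2 and 6, which are heated without any Lewis acid in toluene. The methoxy resonance alone directs the same site and regiochemistry. This gives 7 together with the enantiomer of the cis-fused adduct F1. DBU then equilibrates the mixture to 8 and the enantiomer of the trans-fused adduct F2. Preparative chromatography on a chiral stationary phase separates the two, and the route is rejoined at 8.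

Step 7. Oxygen is small, so capture of the C4 radical may show poor facial selectivity, and the C1=C2 enone may be reduced in competition. The fallback replaces the radical event by an ionic one with a bulky oxygen donor. It sets out from 11. Lithium tri-sec-butylborohydride in THF at −78 °C adds hydride to the terminal C15 and gives the lithium cross-conjugated dienolate F3 with the enolate double bond fixed at C3=C4. 2-(Phenylsulfonyl)-3-phenyloxaziridine then transfers oxygen to C4 from the α face away from the 10β-methyl, and an NH4Cl quench returns to the route at 13.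

Step 13. Hydride abstraction from the hindered silylene enol ether may be sluggish, or oxidation may run on at other allylic positions. The fallback changes to electrophilic selenenylation and syn elimination. It sets out from 21. PhSeCl in CH2Cl2 at −78 °C attacks C7 with cleavage of the O8–Si bond, and aqueous work-up gives the 7-phenylselanyl 8-ketone F4 (C7 configuration of no consequence). H2O2 with pyridine gives the selenoxide F5. Its only β-hydrogens are on C6, so syn elimination gives the C6=C7 enone and rejoins the route at 22.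

Further compounds
F1 | step 4 | enantiomer of the cis-fused adduct | O=C1C(OC)=CC(=O)[C@@]2(C)CC3=C(C(C)(C)O[Si](C(C)(C)C)(C(C)(C)C)O3)C[C@H]21
F2 | step 4 | enantiomer of the trans-fused adduct | O=C1C(OC)=CC(=O)[C@@]2(C)CC3=C(C(C)(C)O[Si](C(C)(C)C)(C(C)(C)C)O3)C[C@@H]21
F3 | step 7 | lithium cross-conjugated dienolate (C3–O, C3=C4, C1=C2) | CC1=C([O-])C=C[C@]2(C)CC3=C(C(C)(C)O[Si](C(C)(C)C)(C(C)(C)C)O3)C[C@H]21.[Li+]
F4 | step 13 | 7-phenylselanyl 8-ketone | CC(=O)O[C@]1(C)[C@@H](OC(=O)[C@@]3(C)O[C@@H]3C)CC[C@]2(C)CC(=O)C([Se]c3ccccc3)(C(C)(C)O[Si](O)(C(C)(C)C)C(C)(C)C)C[C@H]21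
F5 | step 13 | selenoxide | CC(=O)O[C@]1(C)[C@@H](OC(=O)[C@@]3(C)O[C@@H]3C)CC[C@]2(C)CC(=O)C([Se](=O)c3ccccc3)(C(C)(C)O[Si](O)(C(C)(C)C)C(C)(C)C)C[C@H]21
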